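**Plan**
- Cuts: C12–C13 (sp3–sp2 coupling) and C11=C12 (methylenation) remove the dienyl chain. The oxygens at C18, C8 and C6 are traced back to a 3-oxygenated Δ7-6-ketone, and this to a C6–C7 silyl enol ether. Last, C5–C10 and C8–C9 are cut together.
- Enabling feature: in ring B the oxygen-bearing C6 lies 1,4 to C9, C8 carries a methyl group next to C9, and C10 is quaternary. Ring B is therefore the retron of a C5=C6(OSi)–C7=C8 diene plus a C9=C10 E-enoate (C11 = ester carbon). C1–C4 of ring A is the four-atom tether from C10 to C5.
- Forward: a linear triene is joined from methyl geranate (C1–C3, C9–C11, C20), dimethylallene (C4–C6, C18, C19) and bromopropene (C7, C8, C17). One cycloaddition closes rings A and B. Then C11 is reduced, ring A is adjusted (C18–H oxidation, C3 deoxygenation), ring B is oxygenated (C8, then C6), and the chain is finished (C12 by Wittig, C13–C16 from chloroprene).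
- Stereochemistry: the C3 carbinol from an asymmetric prenylboration is the only external source and is deleted later. Alkene geometries and the endo transition state relay it to C5, C9 and C10. C4 comes from directed silylation of the equatorial methyl, C8 from epoxidation anti to C20, and C6 from single-electron reduction to the equatorial alcohol.

Key step: step 8

Convention: labdane numbering throughout. Face M is the decalin face carrying the C10 methyl (C20) and face H is the face carrying H5. TBS = tert-butyldimethylsilyl, Ipc = isopinocampheyl.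
Remark on the chemistry: crystalline (−)-Ipc2BH (derived from (+)-α-pinene) and stabilised chloroprene solution are taken as purchasable.

**Step 1**
Reactants: 1 methyl geranate
Product: 2 methyl (2E)-3-methyl-6-oxohex-2-enoate
Conditions: O3 (1 equiv), CH2Cl2, −78 °C; Me2S, −78 °C to rt
Reagents that add atoms: ozone [O-][O+]=O
Why: Ozonolysis, in which the electrophilic ozone cleaves the electron-rich distal trisubstituted alkene far faster than the ester-conjugated one, so one equivalent should stop at the enoate aldehyde.

**Step 2**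
Reactants: 2 methyl (2E)-3-methyl-6-oxohex-2-enoate; 3 3-methylbuta-1,2-diene
Product: 6 methyl (2E,6R)-6-hydroxy-3,7,7-trimethylnona-2,8-dienoate, via prenylborane 4 (not isolated), via borinate ester 5 (not isolated)
Conditions: (−)-Ipc2BH, 3, THF, −25 to 0 °C; 2, −78 °C; NaOH aq, H2O2, 0 °C to rt
Reagents that add atoms: (−)-diisopinocampheylborane B([C@@H]1C[C@@H]2C[C@H]([C@H]1C)C2(C)C)[C@@H]1C[C@@H]2C[C@H]([C@H]1C)C2(C)C (boron and terpene groups of 4 and 5 only)
Why: Brown allylboration in its reverse-prenylation form, in which allene hydroboration gives the prenylborane, which transfers its tertiary terminus through a closed chair transition state while the Ipc groups derived from (+)-α-pinene direct attack to the Si face of the aldehyde, setting the (R)-carbinol (C3) next to the new gem-dimethyl carbon C4.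

**Step 3**
Reactants: 6 methyl (2E,6R)-6-hydroxy-3,7,7-trimethylnona-2,8-dienoate
Product: 7 methyl (2E,6R)-6-(tert-butyldimethylsilyloxy)-3,7,7-trimethylnona-2,8-dienoate
Conditions: TBSOTf, 2,6-lutidine, CH2Cl2, 0 °C
Reagents that add atoms: tert-butyldimethylsilyl triflate CC(C)(C)[Si](C)(C)OS(=O)(=O)C(F)(F)F
Why: Silyl triflate silylation copes with the neopentyl-type secondary alcohol, and among robust oxygen substituents a trialkylsilyloxy group has the largest equatorial preference, which is what step 8 relies on.

**Step 4**
Reactants: 7 methyl (2E,6R)-6-(tert-butyldimethylsilyloxy)-3,7,7-trimethylnona-2,8-dienoate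
Product: 8 methyl (2E,6R)-6-(tert-butyldimethylsilyloxy)-3,7,7-trimethyl-9-oxonon-2-enoate
Conditions: PdCl2(PhCN)2 (cat.), CuCl2·2H2O (cat.), AgNO2 (cat.), O2 (1 atm), t-BuOH/MeNO2 15:1, rt
Reagents that add atoms: dioxygen O=O
Why: Nitrite-modified aldehyde-selective Wacker-type oxidation, established for vinyl groups on quaternary carbons, where the quaternary allylic centre disfavours Markovnikov attack and the conjugated trisubstituted alkene stays out of the reaction.

**Step 5**
Reactants: 8 methyl (2E,6R)-6-(tert-butyldimethylsilyloxy)-3,7,7-trimethyl-9-oxonon-2-enoate; 9 (E)-1-bromoprop-1-ene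
Product: 11 methyl (2E,6R,10E)-6-(tert-butyldimethylsilyloxy)-9-hydroxy-3,7,7-trimethyldodeca-2,10-dienoate (both C9 epimers), via propenylmagnesium bromide 10 (not isolated)
Conditions: 9, Mg, THF, rt; then 8, THF, −78 °C; H2O
Reagents that add atoms: magnesium [Mg] (in 10 only)
Why: Grignard 1,2-addition, in which the aldehyde reacts at −78 °C much faster than the β,β-disubstituted enoate, the alkenyl reagent largely keeps the E geometry of 9, and the new carbinol centre does not matter because it is oxidised next.

**Step 6**
Reactants: 11 methyl (2E,6R,10E)-6-(tert-butyldimethylsilyloxy)-9-hydroxy-3,7,7-trimethyldodeca-2,10-dienoate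
Product: 12 methyl (2E,6R,10E)-6-(tert-butyldimethylsilyloxy)-3,7,7-trimethyl-9-oxododeca-2,10-dienoate
Conditions: Dess–Martin periodinane, CH2Cl2, 0 °C to rt
Reagents that add atoms: none
Why: Dess–Martin oxidation of the allylic alcohol under neutral conditions should give the E-enone, the stable geometry into which any Z contaminant can relax, without touching silyl ether or enoate.

**Step 7**
Reactants: 12 methyl (2E,6R,10E)-6-(tert-butyldimethylsilyloxy)-3,7,7-trimethyl-9-oxododeca-2,10-dienoate
Product: 13 methyl (2E,6R,8Z,10E)-6,9-bis(tert-butyldimethylsilyloxy)-3,7,7-trimethyldodeca-2,8,10-trienoate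
Conditions: TBSOTf, Et3N, CH2Cl2, −78 to 0 °C
Reagents that add atoms: tert-butyldimethylsilyl triflate CC(C)(C)[Si](C)(C)OS(=O)(=O)C(F)(F)F
Why: Soft enolisation with silyl triflate and amine, known to turn propenyl ketones into cross-conjugated 2-silyloxydienes by loss of an α′ proton (here from C5), while allylic strain between the tertiary alkyl carbon C4 and the propenyl group enforces the Z enol ether, which places C4 on the outside of the diene.

**Step 8**
Reactants: 13 methyl (2E,6R,8Z,10E)-6,9-bis(tert-butyldimethylsilyloxy)-3,7,7-trimethyldodeca-2,8,10-trienoate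
Product: 14 trans-fused cycloadduct methyl (1R,2R,4aS,6R,8aR)-4,6-bis(tert-butyldimethylsilyloxy)-2,5,5,8a-tetramethyl-1,2,4a,5,6,7,8,8a-octahydronaphthalene-1-carboxylate
Conditions: PhMe (0.01 M), BHT (cat.), sealed tube, 190 °C
Reagents that add atoms: none
Why: This is a thermal type 1 intramolecular Diels–Alder reaction, a concerted but asynchronous [4+2] cycloaddition in which the silyloxy group raises the diene HOMO and puts its largest coefficient on C5, which bonds to the electrophilic β-carbon C10 while C8 bonds to the α-carbon C9, the closest known class being the thermal cyclisation of 1,7,9-decatrienoates that carry a 2-silyloxydiene and a β-methyl enoate and give angularly methylated decalins. Ring B is the cyclohexene made by the cycloaddition itself, and ring A closes at the same moment as a six-membered carbocycle from the four-atom tether C1–C4, both in the fused and not the bridged mode. C9 and C10 follow from suprafacial addition to the E-enoate (C11 cis to C20), C5 and C8 from suprafacial addition to a diene whose C4 and C17 both stand outside (C4 cis to C17), and the two pairs are related by the transition state with the ester endo and the tether anti, which gives the trans fusion with C17, C11 and C20 all on face M. The absolute sense comes from C3, because in the chair-like tether the OTBS group prefers the equatorial site and thereby exposes one π-face of each partner. The step thus needs endo/exo and π-facial selectivity; the geminal methyls at C4 speed closure and block 1,5-hydrogen shifts, the facial bias is expected to be only moderate next to the gem-dimethyl carbon, and the adduct of the other face is a C3 diastereomer that chromatography removes, so enantiopurity is not eroded. A cis-fused adduct with the same C9/C10 configuration is not lost, since step 11 deletes C8 as a stereocentre and makes C5 epimerisable to the trans-decalone.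

**Step 9**
Reactants: 14 trans-fused cycloadduct
Product: 15 C11 primary alcohol (C9–CH2OH; 3-OTBS and C6–C7 TBS enol ether kept)
Conditions: LiAlH4, Et2O, 0 °C to rt; H2O, NaOH aq
Reagents that add atoms: none
Why: Hydride reduction of the hindered ester leaves silyl ether and silyl enol ether untouched, and removing the ester now keeps H9 from becoming a vinylogous β-keto ester proton, and C9 from epimerising, once the enone is made.

**Step 10**
Reactants: 15 C11 primary alcohol
Product: 16 11-O-benzyl ether
Conditions: NaH, BnBr, Bu4NI (cat.), THF/DMF, 0 °C to rt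
Reagents that add atoms: benzyl bromide BrCc1ccccc1
Why: Williamson etherification of the only free hydroxyl installs a group that is orthogonal to all silyl groups and can leave by hydrogenolysis at a stage without alkenes.

**Step 11**
Reactants: 16 11-O-benzyl ether
Product: 17 Δ7-6-ketone (11-OBn and 3-OTBS; trans-decalone)
Conditions: Pd(OAc)2 (1.1 equiv), MeCN, rt to 40 °C
Reagents that add atoms: none
Why: Saegusa–Ito oxidation, in which divalent palladium binds C7 of the regiodefined enol ether and β-hydride elimination of H8 gives the Δ7-6-ketone, deleting C8 as a stereocentre and leaving C5 as an epimerisable centre whose stable form is the trans-decalone.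

**Step 12**
Reactants: 17 Δ7-6-ketone
Product: 18 3-hydroxy Δ7-6-ketone
Conditions: HF (48% aq), MeCN, rt
Reagents that add atoms: none
Why: Acidic fluoride desilylation cleaves the remaining secondary TBS ether while enone and benzyl ether are inert.

**Step 13**
Reactants: 18 3-hydroxy Δ7-6-ketone
Product: 21 3,18-diol of the Δ7-6-ketone, via hydrosilyl ether 19 (not isolated), via oxasilolane 20 (not isolated)
Conditions: Et2SiH2, [Ir(cod)OMe]2 (cat.), THF, rt, evaporate; [Ir(cod)OMe]2 (cat.), 3,4,7,8-Me4-phenanthroline (cat.), norbornene, THF, 100 °C; H2O2 aq, KHCO3, THF/MeOH, 50 °C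
Reagents that add atoms: hydrogen peroxide OO; diethylsilane CC[SiH2]CC (silicon of 19 and 20 only)
Why: Hydroxyl-directed iridium-catalysed C–H silylation followed by Tamao–Fleming oxidation, a sequence established on 3-hydroxy-4,4-dimethyl terpenoid A rings that also carry hindered enones, in which the equatorial O–SiHEt2 group is expected to close a five-membered oxasilolane onto the equatorial methyl C18 rather than the axial C19, as it does on those A rings, making C4 stereogenic with CH2O on face H and CH3 on face M.

**Step 14**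
Reactants: 21 3,18-diol of the Δ7-6-ketone
Product: 22 18-O-TBS ether with free 3-OH
Conditions: TBSCl, imidazole, CH2Cl2, 0 °C
Reagents that add atoms: tert-butyldimethylsilyl chloride CC(C)(C)[Si](C)(C)Cl
Why: Selective silylation, since the primary alcohol reacts with the silyl chloride much faster than the secondary C3 hydroxyl flanked by the quaternary C4.

**Step 15**
Reactants: 22 18-O-TBS ether with free 3-OH
Product: 23 3-O-(imidazol-1-ylthiocarbonyl) derivative
Conditions: 1,1′-thiocarbonyldiimidazole, DMAP (cat.), ClCH2CH2Cl, 80 °C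
Reagents that add atoms: 1,1′-thiocarbonyldiimidazole S=C(n1ccnc1)n1ccnc1
Why: Thiocarbonylation under essentially neutral conditions prepares the C3 alcohol for radical deoxygenation without exposing the enone to strong base.

**Step 16**
Reactants: 23 3-O-(imidazol-1-ylthiocarbonyl) derivative
Product: 24 3-deoxy Δ7-6-ketone (11-OBn and 18-OTBS)
Conditions: Bu3SnH, AIBN (cat.), PhMe, 100 °C
Reagents that add atoms: none
Why: Barton–McCombie deoxygenation, in which the stannyl radical adds to sulfur and the released secondary C3 radical is quenched by the tin hydride faster than anything adds to the hindered β,β-disubstituted enone, so the control element at C3 disappears.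

**Step 17**
Reactants: 24 3-deoxy Δ7-6-ketone
Product: 25 7,8-epoxy-6-ketone with the epoxide on face H
Conditions: t-BuOOH, BnMe3NOH (cat.), THF, 0 °C to rt
Reagents that add atoms: tert-butyl hydroperoxide CC(C)(C)OO
Why: Weitz–Scheffer nucleophilic epoxidation, in which the peroxide anion should add to C8 from face H, away from the axial C10 methyl (1,3 to C8) and the C9 side arm, and ring closure on the same face fixes the C8–O and C7–O bonds on face H.

**Step 18**
Reactants: 25 7,8-epoxy-6-ketone
Product: 27 6,8-diol with both hydroxyls equatorial on face H, via hydroxy ketone 26 (not isolated)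
Conditions: SmI2, THF/MeOH, −78 °C; then SmI2, H2O, THF, 0 °C to rt
Reagents that add atoms: none
Why: Two single-electron reductions by divalent samarium, the first a known epoxy ketone to aldol opening in which the ketyl expels the α C7–O bond and leaves C8 untouched, the second a ketone reduction whose ketyl and organosamarium stages keep the bulky O–Sm group equatorial, away from the syn-axial methyls C19 and C20, so that the C6 hydroxyl should end equatorial on face H, an outcome that hydride reagents attacking from the open face H cannot give.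

**Step 19**
Reactants: 27 6,8-diol
Product: 28 6-acetate with free tertiary 8-OH
Conditions: Ac2O, DMAP (cat.), pyridine, rt
Reagents that add atoms: acetic anhydride CC(=O)OC(C)=O
Why: DMAP-catalysed acylation distinguishes the secondary C6 alcohol from the tertiary C8 alcohol, which stays free.

**Step 20**
Reactants: 28 6-acetate
Product: 29 C11 primary alcohol (6-OAc, 8-OH, 18-OTBS)
Conditions: H2 (1 atm), Pd/C, EtOAc, rt
Reagents that add atoms: none
Why: Hydrogenolysis of the benzyl ether is clean here because the molecule holds no alkene at this stage and acetate and silyl ether are stable.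

**Step 21**
Reactants: 29 C11 primary alcohol
Product: 30 C11 aldehyde
Conditions: Dess–Martin periodinane, pyridine, CH2Cl2, 0 °C
Reagents that add atoms: none
Why: Buffered Dess–Martin oxidation gives the β-hydroxy aldehyde without acid or base strong enough to trigger dehydration, retro-aldol cleavage or epimerisation at C9.

**Step 22**
Reactants: 30 C11 aldehyde
Product: 31 C9-vinyl compound (C11=C12)
Conditions: Ph3PCH3Br, KN(SiMe3)2, THF, 0 °C; then 30, −78 to 0 °C
Reagents that add atoms: methyltriphenylphosphonium bromide C[P+](c1ccccc1)(c1ccccc1)c1ccccc1.[Br-]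
Why: Wittig methylenation with the non-stabilised ylide is fast at low temperature, the ylide is too weak a base to deprotonate the tertiary alcohol, and the hindered acetate is not attacked.

**Step 23**
Reactants: 31 C9-vinyl compound; 32 chloroprene (2-chlorobuta-1,3-diene)
Product: 34 18-O-TBS ether of the target, via alkylborane 33 (not isolated)
Conditions: 9-BBN, THF, rt to 40 °C; then K3PO4 aq, 32, Pd(OAc)2 (cat.), SPhos (cat.), BHT, THF, 50 °C, sealed
Reagents that add atoms: 9-borabicyclo[3.3.1]nonane B1C2CCCC1CCC2 (boron of 33 only)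
Why: Hydroboration and B-alkyl Suzuki–Miyaura coupling, in which 9-BBN adds to the terminal carbon C12 of the monosubstituted alkene and the phosphate-activated borane couples with the alkenyl chloride under an electron-rich biarylphosphine palladium catalyst, forming C12–C13 and delivering the 2-substituted 1,3-diene intact.

**Step 24**
Reactants: 34 18-O-TBS ether of the target
Product: 35 target, [(1R,3S,4S,4aR,8S,8aS)-3-hydroxy-8-(hydroxymethyl)-3,4a,8-trimethyl-4-(3-methylidenepent-4-enyl)decahydronaphthalen-1-yl] acetate
Conditions: HF·pyridine, pyridine/THF, 0 °C to rt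
Reagents that add atoms: none
Why: Buffered fluoride desilylation frees the C18 alcohol under mildly acidic conditions that avoid acetyl migration from O6 to the neighbouring O18 and leave the diene and the tertiary alcohol untouched.

**Compound list**
1 | methyl geranate, methyl (2E)-3,7-dimethylocta-2,6-dienoate | COC(=O)/C=C(\C)CCC=C(C)C | starting material
2 | methyl (2E)-3-methyl-6-oxohex-2-enoate | COC(=O)/C=C(\C)CCC=O | intermediate
3 | 3-methylbuta-1,2-diene | CC(C)=C=C | starting material
4 | (3-methylbut-2-enyl)diisopinocampheylborane, Ipc from (+)-α-pinene (not isolated) | CC(C)=CCB([C@@H]1C[C@@H]2C[C@H]([C@H]1C)C2(C)C)[C@@H]1C[C@@H]2C[C@H]([C@H]1C)C2(C)C | intermediate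
5 | diisopinocampheylborinate ester of 6 (not isolated) | COC(=O)/C=C(\C)CC[C@@H](OB([C@@H]1C[C@@H]2C[C@H]([C@H]1C)C2(C)C)[C@@H]1C[C@@H]2C[C@H]([C@H]1C)C2(C)C)C(C)(C)C=C | intermediate
6 | methyl (2E,6R)-6-hydroxy-3,7,7-trimethylnona-2,8-dienoate | COC(=O)/C=C(\C)CC[C@@H](O)C(C)(C)C=C | intermediate
7 | methyl (2E,6R)-6-(tert-butyldimethylsilyloxy)-3,7,7-trimethylnona-2,8-dienoate | COC(=O)/C=C(\C)CC[C@@H](O[Si](C)(C)C(C)(C)C)C(C)(C)C=C | intermediate
8 | methyl (2E,6R)-6-(tert-butyldimethylsilyloxy)-3,7,7-trimethyl-9-oxonon-2-enoate | COC(=O)/C=C(\C)CC[C@@H](O[Si](C)(C)C(C)(C)C)C(C)(C)CC=O | intermediate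
9 | (E)-1-bromoprop-1-ene | C/C=C/Br | starting material
10 | (E)-prop-1-enylmagnesium bromide (not isolated) | C/C=C/[Mg]Br | intermediate
11 | methyl (2E,6R,10E)-6-(tert-butyldimethylsilyloxy)-9-hydroxy-3,7,7-trimethyldodeca-2,10-dienoate, both C9 epimers | COC(=O)/C=C(\C)CC[C@@H](O[Si](C)(C)C(C)(C)C)C(C)(C)CC(O)/C=C/C | intermediate
12 | methyl (2E,6R,10E)-6-(tert-butyldimethylsilyloxy)-3,7,7-trimethyl-9-oxododeca-2,10-dienoate | COC(=O)/C=C(\C)CC[C@@H](O[Si](C)(C)C(C)(C)C)C(C)(C)CC(=O)/C=C/C | intermediate
13 | methyl (2E,6R,8Z,10E)-6,9-bis(tert-butyldimethylsilyloxy)-3,7,7-trimethyldodeca-2,8,10-trienoate | COC(=O)/C=C(\C)CC[C@@H](O[Si](C)(C)C(C)(C)C)C(C)(C)/C=C(O[Si](C)(C)C(C)(C)C)/C=C/C | intermediate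
14 | trans-fused cycloadduct, labdane (3R,5S,8R,9R,10R): C9 ester, C8 methyl, C10 methyl and equatorial 3-OTBS on face M, H5, H8, H9 on face H, C6–C7 TBS enol ether | COC(=O)[C@H]1[C@]2(C)CC[C@@H](O[Si](C)(C)C(C)(C)C)C(C)(C)[C@H]2C(O[Si](C)(C)C(C)(C)C)=C[C@H]1C | intermediate
15 | C11 alcohol, ester of 14 reduced to CH2OH, stereocentres as in 14 | OC[C@H]1[C@]2(C)CC[C@@H](O[Si](C)(C)C(C)(C)C)C(C)(C)[C@H]2C(O[Si](C)(C)C(C)(C)C)=C[C@H]1C | intermediate
16 | 11-O-benzyl ether of 15 | c1ccccc1COC[C@H]1[C@]2(C)CC[C@@H](O[Si](C)(C)C(C)(C)C)C(C)(C)[C@H]2C(O[Si](C)(C)C(C)(C)C)=C[C@H]1C | intermediate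
17 | Δ7-6-ketone, 11-OBn, 3-OTBS, trans-decalone, C11 on face M | c1ccccc1COC[C@H]1[C@]2(C)CC[C@@H](O[Si](C)(C)C(C)(C)C)C(C)(C)[C@H]2C(=O)C=C1C | intermediate
18 | 3-hydroxy Δ7-6-ketone, equatorial 3-OH on face M | c1ccccc1COC[C@H]1[C@]2(C)CC[C@@H](O)C(C)(C)[C@H]2C(=O)C=C1C | intermediate
19 | 3-O-diethylsilyl (Si–H) ether of 18 (not isolated) | c1ccccc1COC[C@H]1[C@]2(C)CC[C@@H](O[SiH](CC)CC)C(C)(C)[C@H]2C(=O)C=C1C | intermediate
20 | oxasilolane O3–SiEt2–C18, C18 equatorial on face H, C19 axial on face M (not isolated) | c1ccccc1COC[C@H]1[C@]2(C)CC[C@H]3O[Si](CC)(CC)C[C@]3(C)[C@H]2C(=O)C=C1C | intermediate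
21 | 3,18-diol of the Δ7-6-ketone | c1ccccc1COC[C@H]1[C@]2(C)CC[C@@H](O)[C@](C)(CO)[C@H]2C(=O)C=C1C | intermediate
22 | 18-O-TBS ether, 3-OH free | c1ccccc1COC[C@H]1[C@]2(C)CC[C@@H](O)[C@](C)(CO[Si](C)(C)C(C)(C)C)[C@H]2C(=O)C=C1C | intermediate
23 | 3-O-(imidazol-1-ylthiocarbonyl) derivative of 22 | c1ccccc1COC[C@H]1[C@]2(C)CC[C@@H](OC(=S)n3ccnc3)[C@](C)(CO[Si](C)(C)C(C)(C)C)[C@H]2C(=O)C=C1C | intermediate
24 | 3-deoxy Δ7-6-ketone, 11-OBn, 18-OTBS | c1ccccc1COC[C@H]1[C@]2(C)CCC[C@](C)(CO[Si](C)(C)C(C)(C)C)[C@H]2C(=O)C=C1C | intermediate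
25 | 7,8-epoxy-6-ketone, epoxide on face H, C8 methyl on face M | c1ccccc1COC[C@H]1[C@]2(C)CCC[C@](C)(CO[Si](C)(C)C(C)(C)C)[C@H]2C(=O)[C@@H]3O[C@]13C | intermediate
26 | 8-hydroxy-6-ketone, equatorial 8-OH on face H (not isolated) | c1ccccc1COC[C@H]1[C@]2(C)CCC[C@](C)(CO[Si](C)(C)C(C)(C)C)[C@H]2C(=O)C[C@]1(C)O | intermediate
27 | 6,8-diol, both hydroxyls equatorial on face H | c1ccccc1COC[C@H]1[C@]2(C)CCC[C@](C)(CO[Si](C)(C)C(C)(C)C)[C@H]2[C@H](O)C[C@]1(C)O | intermediate
28 | 6-acetate of 27 | c1ccccc1COC[C@H]1[C@]2(C)CCC[C@](C)(CO[Si](C)(C)C(C)(C)C)[C@H]2[C@H](OC(C)=O)C[C@]1(C)O | intermediate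
29 | C11 alcohol, 6-OAc, 8-OH, 18-OTBS | OC[C@H]1[C@]2(C)CCC[C@](C)(CO[Si](C)(C)C(C)(C)C)[C@H]2[C@H](OC(C)=O)C[C@]1(C)O | intermediate
30 | C11 aldehyde | O=C[C@H]1[C@]2(C)CCC[C@](C)(CO[Si](C)(C)C(C)(C)C)[C@H]2[C@H](OC(C)=O)C[C@]1(C)O | intermediate
31 | C9-vinyl compound (C11=C12) | C=C[C@H]1[C@]2(C)CCC[C@](C)(CO[Si](C)(C)C(C)(C)C)[C@H]2[C@H](OC(C)=O)C[C@]1(C)O | intermediate
32 | chloroprene, 2-chlorobuta-1,3-diene | C=CC(Cl)=C | starting material
33 | C12 B-alkyl-9-borabicyclo[3.3.1]nonane (not isolated) | C1CC2CCCC(C1)B2CC[C@H]1[C@]2(C)CCC[C@](C)(CO[Si](C)(C)C(C)(C)C)[C@H]2[C@H](OC(C)=O)C[C@]1(C)O | intermediate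
34 | 18-O-TBS ether of the target | C=CC(=C)CC[C@H]1[C@]2(C)CCC[C@](C)(CO[Si](C)(C)C(C)(C)C)[C@H]2[C@H](OC(C)=O)C[C@]1(C)O | intermediate
35 | target, labdane (4S,5S,6R,8S,9S,10R): 6-acetoxy-8,18-dihydroxylabda-13(16),14-diene of the ent series | C=CC(=C)CC[C@H]1[C@]2(C)CCC[C@](C)(CO)[C@H]2[C@H](OC(C)=O)C[C@]1(C)O | target

**Total step count:** 24. **Longest linear sequence:** 24 steps (1 to 35; compounds 3, 9 and 32 enter as purchased).

**Steps most likely to fail**

**Step 8.**
- What may go wrong: the cycloaddition must join C5, which sits next to the quaternary C4, to the fully substituted C10. It may be too slow below the temperature at which the silyl dienol ether degrades. Endo/exo and facial discrimination may also be poor at 190 °C, because the equatorial preference of the C3 substituent is weakened by the adjacent gem-dimethyl carbon.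
- Fallback: form the same two bonds by a stepwise ionic route at low temperature, setting out from enone 12.
  - LiN(SiMe3)2 in THF at −78 °C forms the cross-conjugated lithium dienolate.
  - On warming to 0 °C the dienolate should undergo an intramolecular double Michael addition (C5 to C10, then the ester enolate carbon C9 to C8) to give the saturated trans-decalone ester F1.
  - TBSOTf/Et3N then enolises F1 towards C7, the only accessible side, and the route is rejoined at 14.

**Step 13.**
- What may go wrong: the enone carbonyl may be hydrosilylated, the iridium catalyst may be inhibited, or the neopentyl C–Si bond may oxidise sluggishly.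
- Fallback: palladium chemistry directed from nitrogen instead of silicon, setting out from 18.
  - Dess–Martin oxidation gives the 3,6-dione F2.
  - NH2OH·HCl/NaOAc condenses selectively with the non-conjugated C3 ketone to give the E-oxime F3.
  - Pd(OAc)2 (cat.) and PhI(OAc)2 in AcOH/Ac2O at 80–100 °C acetylate the oxime in situ and acetoxylate the coplanar equatorial methyl through a five-membered palladacycle, giving the 18-acetoxy O-acetyl oxime F4.
  - Aqueous NaHSO3 releases the 18-acetoxy-3,6-dione F5.
  - NaBH4 at low temperature reduces only the saturated C3 ketone, giving the equatorial alcohol F6.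
  - K2CO3/MeOH removes the acetate, and the route is rejoined at 21.

**Step 23.**
- What may go wrong: oxidative addition of the alkenyl chloride may be slow, chloroprene may polymerise or dimerise at the coupling temperature, and the alkylborane may protodeboronate.
- Fallback: build the diene one alkene at a time, setting out from 31.
  - Hydroboration to 33 as before, then coupling with 2-bromoprop-2-en-1-ol (PdCl2(dppf), Cs2CO3 aq, DMF/THF), gives the 2-substituted allylic alcohol F7.
  - MnO2 oxidises only this allylic alcohol, giving the 2-substituted acrolein F8.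
  - Ph3P=CH2 converts the aldehyde into the second alkene, and the route is rejoined at 34.

**Further compounds**
F1 | step 8 | saturated trans-decalone ester, 6-ketone with C8 methyl, C9 ester and C10 methyl on face M, 3-OTBS | COC(=O)[C@H]1[C@]2(C)CC[C@@H](O[Si](C)(C)C(C)(C)C)C(C)(C)[C@H]2C(=O)C[C@H]1C
F2 | step 13 | 3,6-dione (Δ7, 11-OBn) | c1ccccc1COC[C@H]1[C@]2(C)CCC(=O)C(C)(C)[C@H]2C(=O)C=C1C
F3 | step 13 | (E)-3-oxime of F2 | c1ccccc1COC[C@H]1[C@]2(C)CC/C(=N\O)C(C)(C)[C@H]2C(=O)C=C1C
F4 | step 13 | 18-acetoxy O-acetyl oxime | c1ccccc1COC[C@H]1[C@]2(C)CC/C(=N\OC(C)=O)[C@](C)(COC(C)=O)[C@H]2C(=O)C=C1C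
F5 | step 13 | 18-acetoxy-3,6-dione | c1ccccc1COC[C@H]1[C@]2(C)CCC(=O)[C@](C)(COC(C)=O)[C@H]2C(=O)C=C1C
F6 | step 13 | 18-acetoxy-3-hydroxy Δ7-6-ketone, 3-OH equatorial | c1ccccc1COC[C@H]1[C@]2(C)CC[C@@H](O)[C@](C)(COC(C)=O)[C@H]2C(=O)C=C1C
F7 | step 23 | C13 methylidene C14 allylic alcohol | C=C(CO)CC[C@H]1[C@]2(C)CCC[C@](C)(CO[Si](C)(C)C(C)(C)C)[C@H]2[C@H](OC(C)=O)C[C@]1(C)O
F8 | step 23 | 2-substituted acrolein | C=C(C=O)CC[C@H]1[C@]2(C)CCC[C@](C)(CO[Si](C)(C)C(C)(C)C)[C@H]2[C@H](OC(C)=O)C[C@]1(C)O
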